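**Strategy.** Ring A is disconnected completely. It is a pentasubstituted, phloroglucinol-type benzene (O1 on C8a, OH on C5 and C7, geranyl on C6, H on C8) and is assembled on a preformed, enantiopure ring C. Light-induced Wolff rearrangement of a dihydropyranone diazoketone gives a vinylketene that takes up a geranyl-substituted siloxyalkyne. One operation forms C8–C8a, C5–C6, C7–C8 and C4a–C5 and places the geranyl group unambiguously between the oxygenated carbons C5 and C7. The precursor is the (S)-2-aryl-2,3-dihydro-4H-pyran-4-one with a diazoacetyl group at C6; its stereocentre comes from a catalytic asymmetric hetero-Diels–Alder reaction. The 4'- and 7-oxygens carry triisopropylsilyl groups, removed together at the end.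

Key step: step 8

Remark: flavanone numbering is used (O1, C2, C3, C4, C4a, C5–C8, C8a; ring C is the pyranone, ring A the benzene). The ketene/ynol ether cycloadduct is a 4-alkenyl-3-silyloxy-2-geranylcyclobut-2-enone. The carboxyl group is freed without hydroxide and the diazo carbon is brought in with TMSCHN2, to protect the aryl silyl ether, the O1–C2 bond and the enone. HC≡CMgBr in THF, anhydrous tBuOOH in decane and TMSCHN2 are taken as commercial.

**Step 1**
Reactants: 1 4-hydroxybenzaldehyde
Product: 2 4-(triisopropylsilyloxy)benzaldehyde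
Conditions: TIPSCl, imidazole, DMF, rt
Reagents that add atoms: triisopropylsilyl chloride, CC(C)[Si](Cl)(C(C)C)C(C)C
Why: Imidazole-promoted O-silylation of the phenol gives a bulky aryl silyl ether that should survive Lewis acid, TFA, the ester cleavage and the acyl chloride, and leave with fluoride at the end.

**Step 2**
Reactants: 3 ethyl 2,4-dioxovalerate
Product: 4 ethyl (2Z)-2,4-bis(trimethylsilyloxy)penta-2,4-dienoate
Conditions: TMSOTf (2.2 equiv), Et3N (2.5 equiv), Et2O, 0 °C → rt; used crude under argon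
Reagents that add atoms: trimethylsilyl trifluoromethanesulfonate, C[Si](C)(C)OS(=O)(=O)C(F)(F)F
Why: Soft enolisation and double O-silylation of the 1,3-dicarbonyl unit should give the 1,3-bis(silyloxy)diene, since only the methyl group can supply the second enol ether; the Z geometry expected from the chelated enol is lost later and is of no consequence.

**Step 3**
Reactants: 2 4-(triisopropylsilyloxy)benzaldehyde; 4 ethyl (2Z)-2,4-bis(trimethylsilyloxy)penta-2,4-dienoate
Product: 6 ethyl (2S)-4-oxo-2-[4-(triisopropylsilyloxy)phenyl]-3,4-dihydro-2H-pyran-6-carboxylate, via silyl aldol adduct 5 (not isolated)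
Conditions: Ti(OiPr)4 (10 mol %), (S)-BINOL (20 mol %), 4 Å MS, Et2O, −20 °C; then TFA, CH2Cl2, 0 °C
Reagents that add atoms: none
Why: Formal asymmetric hetero-Diels–Alder reaction (BINOL–titanate-catalysed Mukaiyama aldol of the diene CH2 terminus, then acid-induced desilylation, hemiketalisation of the δ-hydroxyl onto the α-keto ester carbon and dehydration); the (S)-BINOL titanate is expected to direct the diene to the Si face of the aldehyde, which sets C2 as S, and the ring closure does not touch that centre.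

**Step 4**
Reactants: 6 ethyl (2S)-4-oxo-2-[4-(triisopropylsilyloxy)phenyl]-3,4-dihydro-2H-pyran-6-carboxylate
Product: 7 (2S)-4-oxo-2-[4-(triisopropylsilyloxy)phenyl]-3,4-dihydro-2H-pyran-6-carboxylic acid
Conditions: Me3SnOH (4 equiv), ClCH2CH2Cl, 70 °C; cold 0.5 M HCl wash
Reagents that add atoms: trimethyltin hydroxide, C[Sn](C)(C)O
Why: Tin hydroxide-mediated ester cleavage of the conjugation-activated ester is close to neutral, so the base-labile aryl silyl ether should stay and ring C should not open by retro-oxa-Michael reaction, which would racemise C2.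

**Step 5**
Reactants: 7 (2S)-4-oxo-2-[4-(triisopropylsilyloxy)phenyl]-3,4-dihydro-2H-pyran-6-carboxylic acid
Product: 9 (S)-6-(2-diazoacetyl)-2-[4-(triisopropylsilyloxy)phenyl]-2,3-dihydro-4H-pyran-4-one, via acid chloride 8 (not isolated)
Conditions: (COCl)2, DMF (cat.), CH2Cl2, 0 °C → rt, evaporate; TMSCHN2 (2.2 equiv), MeCN/THF, 0 °C, dark
Reagents that add atoms: trimethylsilyldiazomethane, C[Si](C)(C)C=[N+]=[N-]
Why: Arndt–Eistert-type acylation of a diazoalkane by the acid chloride, with chloride removing the silyl group; the bulky, less dipolarophilic reagent and the donation of O1 into C5 should keep 1,3-dipolar addition to the C5=C6 bond slow.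

**Step 6**
Reactants: 10 geranyl bromide
Product: 11 (E)-5,9-dimethyldeca-4,8-dien-1-yne
Conditions: HC≡CMgBr (3 equiv), CuCl (10 mol %), THF, 0 → 50 °C
Reagents that add atoms: ethynylmagnesium bromide, C#C[Mg]Br
Why: Copper-catalysed SN2 allylic substitution of the primary bromide by the alkynyl Grignard reagent should give the skipped enyne at the unhindered carbon with the E olefin kept; excess Grignard reagent suppresses double alkylation.

**Step 7**
Reactants: 11 (E)-5,9-dimethyldeca-4,8-dien-1-yne
Product: 14 (E)-[(5,9-dimethyldeca-4,8-dien-1-yn-1-yl)oxy]triisopropylsilane, via lithium acetylide 12 (not isolated), via lithium ynolate 13 (not isolated)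
Conditions: n-BuLi, THF, −78 °C; LiOOtBu [from tBuOOH and LiN(SiMe3)2, THF, −78 °C], −78 → 0 °C; TIPSOTf, −78 → 0 °C
Reagents that add atoms: tert-butyl hydroperoxide, CC(C)(C)OO; triisopropylsilyl trifluoromethanesulfonate, CC(C)[Si](OS(=O)(=O)C(F)(F)F)(C(C)C)C(C)C
Why: Electrophilic oxygen transfer from the lithium peroxide to the acetylide (acetylide-to-ynolate oxidation) followed by O-silylation with the hard, bulky silyl triflate is the standard entry to triisopropylsilyl ynol ethers, and the nucleophilic oxidant should ignore the trisubstituted olefins.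

**Step 8**
Reactants: 9 (S)-6-(2-diazoacetyl)-2-[4-(triisopropylsilyloxy)phenyl]-2,3-dihydro-4H-pyran-4-one; 14 (E)-[(5,9-dimethyldeca-4,8-dien-1-yn-1-yl)oxy]triisopropylsilane
Product: 19 (S)-6-geranyl-5-hydroxy-7,4'-bis(triisopropylsilyloxy)flavanone, via vinylketene 15 (not isolated), via vinylcyclobutenone 16 (not isolated), via dienylketene 17 (not isolated), via cyclohexadienone 18 (not isolated)
Conditions: 14 (1.5 equiv), hν (365 nm), degassed ClCH2CH2Cl, rt; then 80 °C, dark
Reagents that add atoms: none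
Why: Light expels N2 from 9 and pyranone C6 shifts to the diazo carbon (Wolff rearrangement, forming C8–C8a) to give vinylketene 15, whose electrophilic carbonyl carbon (future C5) bonds to the nucleophilic, geranyl-bearing carbon of ynol ether 14 while its α-carbon (future C8) bonds to the silyloxy-bearing carbon, giving cyclobutenone 16 by [2+2] cycloaddition. Heating opens 16 by reversible 4π electrocyclic cleavage of the former ketene C=C bond to dienylketene 17, and a thermal disrotatory 6π electrocyclisation between the ketene carbon and pyranone C5 closes ring A through the C4a–C5 bond; enolisation of dienone 18 to the aromatic phenol, hydrogen-bonded to C4=O, drives the cascade. The closest known reaction type is the Danheiser benzannulation of alkenyl α-diazo ketones with siloxyalkynes in its photochemical Wolff version. No stereocentre that survives is created (C4 of 16 and C4a of 18 are transient), and C2 should stay untouched because no acid, base or metal is present. The regiochemistry the step needs, geranyl on C6 between the C5 hydroxyl and the C7 silyl ether with hydrogen on C8, is fixed by the polarity match of ketene and ynol ether. Irradiation near 365 nm should address the diazoketone and spare product 19, and the isolated geranyl olefins are far poorer ketene partners than the ynol ether.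

**Step 9**
Reactants: 19 (S)-6-geranyl-5-hydroxy-7,4'-bis(triisopropylsilyloxy)flavanone
Product: 20 Bonannione A
Conditions: HF·pyridine, pyridine, THF, 0 °C → rt
Reagents that add atoms: none
Why: Fluoride-mediated cleavage of both aryl silyl ethers under buffered conditions should avoid base-induced opening of ring C to the chalcone (loss of C2 configuration) and acid-induced cyclisation of a phenol onto the geranyl olefin.

**Compound list**
1 | 4-hydroxybenzaldehyde | O=Cc1ccc(O)cc1 | starting material
2 | 4-(triisopropylsilyloxy)benzaldehyde | O=Cc1ccc(O[Si](C(C)C)(C(C)C)C(C)C)cc1 | intermediate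
3 | ethyl 2,4-dioxovalerate | CCOC(=O)C(=O)CC(C)=O | starting material
4 | ethyl (2Z)-2,4-bis(trimethylsilyloxy)penta-2,4-dienoate | CCOC(=O)/C(O[Si](C)(C)C)=C/C(=C)O[Si](C)(C)C | intermediate
5 | ethyl (2Z,6S)-4-oxo-2,6-bis(trimethylsilyloxy)-6-[4-(triisopropylsilyloxy)phenyl]hex-2-enoate | CCOC(=O)/C(O[Si](C)(C)C)=C/C(=O)C[C@H](O[Si](C)(C)C)c1ccc(O[Si](C(C)C)(C(C)C)C(C)C)cc1 | intermediate (not isolated)
6 | ethyl (2S)-4-oxo-2-[4-(triisopropylsilyloxy)phenyl]-3,4-dihydro-2H-pyran-6-carboxylate | CCOC(=O)C1=CC(=O)C[C@@H](c2ccc(O[Si](C(C)C)(C(C)C)C(C)C)cc2)O1 | intermediate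
7 | (2S)-4-oxo-2-[4-(triisopropylsilyloxy)phenyl]-3,4-dihydro-2H-pyran-6-carboxylic acid | OC(=O)C1=CC(=O)C[C@@H](c2ccc(O[Si](C(C)C)(C(C)C)C(C)C)cc2)O1 | intermediate
8 | (2S)-4-oxo-2-[4-(triisopropylsilyloxy)phenyl]-3,4-dihydro-2H-pyran-6-carbonyl chloride | ClC(=O)C1=CC(=O)C[C@@H](c2ccc(O[Si](C(C)C)(C(C)C)C(C)C)cc2)O1 | intermediate (not isolated)
9 | (S)-6-(2-diazoacetyl)-2-[4-(triisopropylsilyloxy)phenyl]-2,3-dihydro-4H-pyran-4-one | [N-]=[N+]=CC(=O)C1=CC(=O)C[C@@H](c2ccc(O[Si](C(C)C)(C(C)C)C(C)C)cc2)O1 | intermediate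
10 | geranyl bromide, (E)-1-bromo-3,7-dimethylocta-2,6-diene | CC(C)=CCC/C(C)=C/CBr | starting material
11 | (E)-5,9-dimethyldeca-4,8-dien-1-yne | CC(C)=CCC/C(C)=C/CC#C | intermediate
12 | lithium (E)-5,9-dimethyldeca-4,8-dien-1-yn-1-ide | CC(C)=CCC/C(C)=C/CC#[C-].[Li+] | intermediate (not isolated)
13 | lithium (E)-5,9-dimethyldeca-4,8-dien-1-yn-1-olate | CC(C)=CCC/C(C)=C/CC#C[O-].[Li+] | intermediate (not isolated)
14 | (E)-[(5,9-dimethyldeca-4,8-dien-1-yn-1-yl)oxy]triisopropylsilane | CC(C)=CCC/C(C)=C/CC#CO[Si](C(C)C)(C(C)C)C(C)C | intermediate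
15 | (S)-6-(2-oxoethenyl)-2-[4-(triisopropylsilyloxy)phenyl]-2,3-dihydro-4H-pyran-4-one (vinylketene) | O=C=CC1=CC(=O)C[C@@H](c2ccc(O[Si](C(C)C)(C(C)C)C(C)C)cc2)O1 | intermediate (not isolated)
16 | 2-geranyl-4-{(2S)-4-oxo-2-[4-(triisopropylsilyloxy)phenyl]-3,4-dihydro-2H-pyran-6-yl}-3-(triisopropylsilyloxy)cyclobut-2-en-1-one (either C4 epimer) | CC(C)=CCC/C(C)=C/CC1=C(O[Si](C(C)C)(C(C)C)C(C)C)C(C2=CC(=O)C[C@@H](c3ccc(O[Si](C(C)C)(C(C)C)C(C)C)cc3)O2)C1=O | intermediate (not isolated)
17 | (S)-6-[(1E,5E)-6,10-dimethyl-3-(oxomethylidene)-2-(triisopropylsilyloxy)undeca-1,5,9-trien-1-yl]-2-[4-(triisopropylsilyloxy)phenyl]-2,3-dihydro-4H-pyran-4-one (dienylketene, ketene cis to the pyranone across the central C=C) | CC(C)=CCC/C(C)=C/CC(=C=O)/C(O[Si](C(C)C)(C(C)C)C(C)C)=C\C1=CC(=O)C[C@@H](c2ccc(O[Si](C(C)C)(C(C)C)C(C)C)cc2)O1 | intermediate (not isolated)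
18 | (2S)-6-geranyl-7-(triisopropylsilyloxy)-2-[4-(triisopropylsilyloxy)phenyl]-2,3-dihydrochromene-4,5(4aH)-dione (either C4a epimer) | CC(C)=CCC/C(C)=C/CC1=C(O[Si](C(C)C)(C(C)C)C(C)C)C=C2O[C@H](c3ccc(O[Si](C(C)C)(C(C)C)C(C)C)cc3)CC(=O)C2C1=O | intermediate (not isolated)
19 | (S)-6-geranyl-5-hydroxy-7,4'-bis(triisopropylsilyloxy)flavanone | CC(C)=CCC/C(C)=C/Cc1c(O[Si](C(C)C)(C(C)C)C(C)C)cc2c(c1O)C(=O)C[C@@H](c1ccc(O[Si](C(C)C)(C(C)C)C(C)C)cc1)O2 | intermediate
20 | Bonannione A, (2S)-6-geranyl-5,7-dihydroxy-2-(4-hydroxyphenyl)-2,3-dihydro-4H-chromen-4-one | CC(C)=CCC/C(C)=C/Cc1c(O)cc2c(c1O)C(=O)C[C@@H](c1ccc(O)cc1)O2 | target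

**Step count.** Total: 9 steps. Longest linear sequence: 6 steps (1 → 2 → 6 → 7 → 9 → 19 → 20; equally 3 → 4 → 6 → …).

**Steps most likely to fail**

Step 8. The enone chromophore of ring C may be excited along with the diazoketone and enter [2+2] photocycloaddition with the olefins or the alkyne, or the carbene may be diverted before the 1,2-shift, so that the cascade starves. The fallback makes the same vinylketene in the dark by dehydrochlorination. It sets out from 9: silver benzoate (PhCO2Ag, cat.), Et3N, THF/H2O, rt (Arndt–Eistert homologation) should give [(2S)-4-oxo-2-[4-(triisopropylsilyloxy)phenyl]-3,4-dihydro-2H-pyran-6-yl]acetic acid F1. Oxalyl chloride with catalytic DMF converts it into [(2S)-4-oxo-2-[4-(triisopropylsilyloxy)phenyl]-3,4-dihydro-2H-pyran-6-yl]acetyl chloride F2. Slow addition of Et3N to F2 and 14 in toluene (rt, then 80 °C) should generate vinylketene 15 by 1,2-elimination of HCl; it is trapped by the ynol ether and runs through 16, 17 and 18, returning to the route at 19.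

Step 5. Dipolar addition of the diazoalkane to the doubly activated C5=C6 bond may compete with acylation, or the acid chloride may degrade before it is trapped. The fallback builds the diazo group by diazo transfer. It sets out from 7 through its chloride 8: Stille coupling with Me4Sn (PdCl2(PPh3)2 cat., toluene, 60 °C) should give (S)-6-acetyl-2-[4-(triisopropylsilyloxy)phenyl]-2,3-dihydro-4H-pyran-4-one F3. Kinetic enolisation of the acetyl group (LiN(SiMe3)2, THF, −78 °C) and trapping with CF3CO2CH2CF3 gives the trifluoroacetyl diketone (S)-6-(4,4,4-trifluoro-3-oxobutanoyl)-2-[4-(triisopropylsilyloxy)phenyl]-2,3-dihydro-4H-pyran-4-one F4. Detrifluoroacetylative diazo transfer (MsN3, Et3N, H2O, MeCN, rt) returns to the route at 9.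

Step 3. Facial discrimination may be poor with a diene that carries a chelating ester, or the diene may be protodesilylated before C–C bond formation. The fallback sets the stereocentre first and closes ring C afterwards. It sets out from 2: aldol addition of acetone under a D-proline-derived prolinamide catalyst (the D series is expected to give the S carbinol) gives (S)-4-hydroxy-4-[4-(triisopropylsilyloxy)phenyl]butan-2-one F5. Silylation (TESCl, imidazole, CH2Cl2) gives (S)-4-(triethylsilyloxy)-4-[4-(triisopropylsilyloxy)phenyl]butan-2-one F6. Claisen condensation of its kinetic methyl enolate with diethyl oxalate (LiN(SiMe3)2, THF, −78 °C) gives ethyl (S)-2,4-dioxo-6-(triethylsilyloxy)-6-[4-(triisopropylsilyloxy)phenyl]hexanoate F7. TFA in wet CH2Cl2 at 0 °C removes the triethylsilyl group and cyclodehydrates, returning to the route at 6.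

**Further compounds**
F1 | step 8 | [(2S)-4-oxo-2-[4-(triisopropylsilyloxy)phenyl]-3,4-dihydro-2H-pyran-6-yl]acetic acid | OC(=O)CC1=CC(=O)C[C@@H](c2ccc(O[Si](C(C)C)(C(C)C)C(C)C)cc2)O1
F2 | step 8 | [(2S)-4-oxo-2-[4-(triisopropylsilyloxy)phenyl]-3,4-dihydro-2H-pyran-6-yl]acetyl chloride | ClC(=O)CC1=CC(=O)C[C@@H](c2ccc(O[Si](C(C)C)(C(C)C)C(C)C)cc2)O1
F3 | step 5 | (S)-6-acetyl-2-[4-(triisopropylsilyloxy)phenyl]-2,3-dihydro-4H-pyran-4-one | CC(=O)C1=CC(=O)C[C@@H](c2ccc(O[Si](C(C)C)(C(C)C)C(C)C)cc2)O1
F4 | step 5 | (S)-6-(4,4,4-trifluoro-3-oxobutanoyl)-2-[4-(triisopropylsilyloxy)phenyl]-2,3-dihydro-4H-pyran-4-one | FC(F)(F)C(=O)CC(=O)C1=CC(=O)C[C@@H](c2ccc(O[Si](C(C)C)(C(C)C)C(C)C)cc2)O1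
F5 | step 3 | (S)-4-hydroxy-4-[4-(triisopropylsilyloxy)phenyl]butan-2-one | CC(=O)C[C@H](O)c1ccc(O[Si](C(C)C)(C(C)C)C(C)C)cc1
F6 | step 3 | (S)-4-(triethylsilyloxy)-4-[4-(triisopropylsilyloxy)phenyl]butan-2-one | CC(=O)C[C@H](O[Si](CC)(CC)CC)c1ccc(O[Si](C(C)C)(C(C)C)C(C)C)cc1
F7 | step 3 | ethyl (S)-2,4-dioxo-6-(triethylsilyloxy)-6-[4-(triisopropylsilyloxy)phenyl]hexanoate | CCOC(=O)C(=O)CC(=O)C[C@H](O[Si](CC)(CC)CC)c1ccc(O[Si](C(C)C)(C(C)C)C(C)C)cc1
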